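**Plan**

- The aldehyde is carried as a dimethyl acetal. The furan (O1, C2 bearing CH2CO2Me, C3=C4, C5 bearing the C11 chain) is opened at O1–C2 and read as the dehydrated form of a 3,6-dihydro-1,2-dioxine. Furan C2–C5 are the four sp2 carbons of a (3E,5E)-dienoate and the ring oxygen comes from O2.
- The diene is cut at its central C4–C5 bond (Suzuki coupling) into an (E)-alkenyl iodide and an (E)-alkenylboronate. The iodide goes back through a Takai olefination to an ester aldehyde, whose C3 acetal arm comes from hydroformylation of a vinyl group.
- The vinyl-bearing stereocentre is cut at its C–butyl bond (SN2′ butylation of an allylic bromide made by cross-metathesis).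
- Forward, the chain is joined first (metathesis, butylation, hydroformylation, acetal, half-reduction, iodo-olefination, Suzuki). The only ring then arises as a six-membered peroxide ([4+2] with singlet oxygen) and contracts to the furan; acetal hydrolysis ends the route.
- The single stereocentre comes from the copper/Taniaphos allylic alkylation. It never sits next to an acidic position afterwards, and the two peroxide stereocentres are transient.

Key step: step 10

Assumption: the Taniaphos enantiomer written as (R,Rp) is taken to be the one whose sense of induction with (E)-allylic bromides gives the (R) branched product; if the sense is the reverse, the mirror-image ligand is used.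

Remark: dioxine 13 should form as both cis diastereomers, because the remote centre does not bias the diene faces. One is drawn, and 14 and 15 are drawn for deprotonation at the ring carbon next to the acetate arm; the other diastereomer and the other regiochemistry converge on 16.

**Route**

Step 1
Reactants: 1 methyl dec-9-enoate; 2 (E)-1,4-dibromobut-2-ene
Product: 3 methyl (9E)-11-bromoundec-9-enoate
Conditions: second-generation Grubbs catalyst (2 mol%), 2 (3 equiv), CH2Cl2, 40 °C
Reagents that add atoms: none
Why: Olefin cross-metathesis of a terminal alkene with an excess of the symmetrical dibromide should give the (E)-allylic bromide preferentially, with volatile allyl bromide as co-product and the ester inert to the ruthenium carbene.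

Step 2
Reactants: 3 methyl (9E)-11-bromoundec-9-enoate; 4 butylmagnesium bromide
Product: 5 methyl (9R)-9-butylundec-10-enoate
Conditions: CuBr·SMe2 (3 mol%), (R,Rp)-Taniaphos (3.6 mol%), 4 (1.2 equiv in Et2O, slow addition), CH2Cl2, −75 °C
Reagents that add atoms: none
Why: Copper-catalysed asymmetric allylic alkylation (SN2′) delivers butyl to the γ-carbon anti to bromide, the Taniaphos-bound copper choosing the alkene face and so setting C9 as R, while the methyl ester should not be attacked by the Grignard reagent at this temperature.

Step 3
Reactants: 5 methyl (9R)-9-butylundec-10-enoate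
Product: 6 methyl (9R)-9-butyl-12-oxododecanoate
Conditions: Rh(acac)(CO)2 (1 mol%), Xantphos (2 mol%), CO/H2 (1:1, 20 bar), toluene, 80 °C
Reagents that add atoms: carbon monoxide, [C-]#[O+]
Why: Rhodium-catalysed hydroformylation with the wide-bite-angle diphosphine places the formyl group on the terminal carbon, helped by the branched allylic position, and under CO pressure the hydride should not walk along the chain, so C9 keeps its configuration.

Step 4
Reactants: 6 methyl (9R)-9-butyl-12-oxododecanoate
Product: 7 methyl (9R)-9-butyl-12,12-dimethoxydodecanoate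
Conditions: HC(OMe)3 (3 equiv), PPTS (5 mol%), MeOH, rt
Reagents that add atoms: trimethyl orthoformate, COC(OC)OC; methanol, CO
Why: Acid-catalysed acetalisation is driven to completion by the orthoformate as water scavenger, and the methyl ester is unchanged in methanol.

Step 5
Reactants: 7 methyl (9R)-9-butyl-12,12-dimethoxydodecanoate
Product: 8 (9R)-9-butyl-12,12-dimethoxydodecanal
Conditions: iBu2AlH (1.05 equiv), CH2Cl2, −78 °C; aq. potassium sodium tartrate
Reagents that add atoms: none
Why: Partial ester reduction works because the aluminium hemiacetal formed by one hydride transfer is stable at −78 °C and releases the aldehyde only on work-up, the acetal being inert to the hydride.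

Step 6
Reactants: 8 (9R)-9-butyl-12,12-dimethoxydodecanal
Product: 9 (1E,10R)-10-butyl-1-iodo-13,13-dimethoxytridec-1-ene
Conditions: CrCl2 (6 equiv), CHI3 (2 equiv), 1,4-dioxane/THF (6:1), 0 °C to rt
Reagents that add atoms: iodoform, IC(I)I
Why: In the Takai olefination the geminal dichromium species formed from iodoform and CrCl2 (divalent chromium) adds to the aldehyde and eliminates to give mainly the (E)-iodoalkene, under conditions that acetals tolerate.

Step 7
Reactants: 10 methyl but-3-ynoate
Product: 11 methyl (3E)-4-(4,4,5,5-tetramethyl-1,3,2-dioxaborolan-2-yl)but-3-enoate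
Conditions: pinacolborane (1.1 equiv), Cy2BH (5 mol%), neat, rt
Reagents that add atoms: pinacolborane, [H]B1OC(C)(C)C(C)(C)O1
Why: Dialkylborane-catalysed syn hydroboration of the terminal alkyne puts boron on the terminal carbon and gives the (E)-alkenylboronate, and the absence of any base avoids isomerisation of the alkynoate to the allenoate.

Step 8
Reactants: 9 (1E,10R)-10-butyl-1-iodo-13,13-dimethoxytridec-1-ene; 11 methyl (3E)-4-(4,4,5,5-tetramethyl-1,3,2-dioxaborolan-2-yl)but-3-enoate
Product: 12 methyl (3E,5E,14R)-14-butyl-17,17-dimethoxyheptadeca-3,5-dienoate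
Conditions: Pd(OAc)2 (5 mol%), SPhos (10 mol%), K3PO4 (2 equiv), 11 (1.3 equiv), degassed THF/H2O (10:1), rt
Reagents that add atoms: none
Why: Suzuki–Miyaura coupling of an (E)-alkenyl iodide with an (E)-alkenylboronate proceeds with retention at both alkenes, and the weak phosphate base at room temperature should leave the skipped dienoate out of conjugation with the ester.

Step 9
Reactants: 12 methyl (3E,5E,14R)-14-butyl-17,17-dimethoxyheptadeca-3,5-dienoate
Product: 13 methyl 2-{(3S,6R)-6-[(8R)-8-butyl-11,11-dimethoxyundecyl]-3,6-dihydro-1,2-dioxin-3-yl}acetate (cis; mixed with its (3R,6S) cis diastereomer)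
Conditions: O2, 5,10,15,20-tetraphenylporphyrin (0.5 mol%), visible light, CH2Cl2, 0 °C
Reagents that add atoms: dioxygen, O=O
Why: Singlet oxygen adds suprafacially across the s-cis conformer of the (E,E)-diene in a [4+2] cycloaddition, which gives the cis-3,6-disubstituted dihydrodioxine, both ring faces being used because the C14 centre is too remote to discriminate.

Step 10
Reactants: 13 methyl 2-{(3S,6R)-6-[(8R)-8-butyl-11,11-dimethoxyundecyl]-3,6-dihydro-1,2-dioxin-3-yl}acetate
Product: 16 methyl 2-{5-[(8R)-8-butyl-11,11-dimethoxyundecyl]furan-2-yl}acetate, via cis-γ-hydroxy enone 14 (not isolated), via 2-hydroxy-2,5-dihydrofuran 15 (not isolated)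
Conditions: Et3N (0.5 equiv), CH2Cl2, rt; evaporate; then TsOH·H2O (2 mol%), 4 Å MS, CH2Cl2, 0 °C to rt
Reagents that add atoms: none
Why: In this Kornblum–DeLaMare rearrangement Et3N removes one of the allylic hydrogens on a peroxide carbon (C3 or C6) in an E2-type step across the weak O–O bond, giving a γ-hydroxy enone whose alkene is Z because it was the ring alkene. The freed hydroxyl then adds to the ketone carbon in a 5-exo-trig closure at oxygen (furan O1–C2) to give the 2-hydroxy-2,5-dihydrofuran, and TsOH-catalysed loss of water aromatises it; the closest known reaction type is the amine-induced rearrangement of 3,6-dihydro-1,2-dioxines to cis-γ-hydroxy enones followed by their acid dehydration to furans. No stereocentre is created and both peroxide centres are erased, so either cis diastereomer of 13 and either site of deprotonation converge on 16. The selectivity needed is O–O cleavage in preference to β-elimination of the peroxide towards the ester, and it is secured because Et3N cannot enolise the ester whereas the E2 step breaks the weak peroxide bond. The C8 centre of the side chain has no acidic neighbour, and the sieves keep the acetal dry; any acetal lost here would only anticipate step 11.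

Step 11
Reactants: 16 methyl 2-{5-[(8R)-8-butyl-11,11-dimethoxyundecyl]furan-2-yl}acetate
Product: 17 methyl 2-{5-[(8R)-8-butyl-11-oxoundecyl]furan-2-yl}acetate
Conditions: TsOH·H2O (10 mol%), acetone/H2O (10:1), rt
Reagents that add atoms: water, O
Why: Acid-catalysed acetal hydrolysis in wet acetone is mild enough to leave the 2,5-dialkylfuran, the methyl ester and the remote stereocentre untouched.

**Compound list**

1 | methyl dec-9-enoate | C=CCCCCCCCC(=O)OC | starting material
2 | (E)-1,4-dibromobut-2-ene | BrC/C=C/CBr | starting material
3 | methyl (9E)-11-bromoundec-9-enoate | COC(=O)CCCCCCC/C=C/CBr | intermediate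
4 | butylmagnesium bromide | CCCC[Mg]Br | starting material
5 | methyl (9R)-9-butylundec-10-enoate | CCCC[C@@H](C=C)CCCCCCCC(=O)OC | intermediate
6 | methyl (9R)-9-butyl-12-oxododecanoate | CCCC[C@@H](CCC=O)CCCCCCCC(=O)OC | intermediate
7 | methyl (9R)-9-butyl-12,12-dimethoxydodecanoate | CCCC[C@@H](CCC(OC)OC)CCCCCCCC(=O)OC | intermediate
8 | (9R)-9-butyl-12,12-dimethoxydodecanal | CCCC[C@@H](CCC(OC)OC)CCCCCCCC=O | intermediate
9 | (1E,10R)-10-butyl-1-iodo-13,13-dimethoxytridec-1-ene | CCCC[C@@H](CCC(OC)OC)CCCCCCC/C=C/I | intermediate
10 | methyl but-3-ynoate | C#CCC(=O)OC | starting material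
11 | methyl (3E)-4-(4,4,5,5-tetramethyl-1,3,2-dioxaborolan-2-yl)but-3-enoate | COC(=O)C/C=C/B1OC(C)(C)C(C)(C)O1 | intermediate
12 | methyl (3E,5E,14R)-14-butyl-17,17-dimethoxyheptadeca-3,5-dienoate | CCCC[C@@H](CCC(OC)OC)CCCCCCC/C=C/C=C/CC(=O)OC | intermediate
13 | methyl 2-{(3S,6R)-6-[(8R)-8-butyl-11,11-dimethoxyundecyl]-3,6-dihydro-1,2-dioxin-3-yl}acetate (cis; formed together with its (3R,6S) cis diastereomer) | CCCC[C@@H](CCC(OC)OC)CCCCCCC[C@@H]1C=C[C@H](CC(=O)OC)OO1 | intermediate
14 | methyl (4Z,6R,14R)-14-butyl-6-hydroxy-17,17-dimethoxy-3-oxoheptadec-4-enoate (cis-γ-hydroxy enone, not isolated, step 10) | CCCC[C@@H](CCC(OC)OC)CCCCCCC[C@@H](O)/C=C\C(=O)CC(=O)OC | intermediate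
15 | methyl 2-{(5R)-5-[(8R)-8-butyl-11,11-dimethoxyundecyl]-2-hydroxy-2,5-dihydrofuran-2-yl}acetate (both C2 epimers, not isolated, step 10) | CCCC[C@@H](CCC(OC)OC)CCCCCCC[C@@H]1C=CC(O)(CC(=O)OC)O1 | intermediate
16 | methyl 2-{5-[(8R)-8-butyl-11,11-dimethoxyundecyl]furan-2-yl}acetate | CCCC[C@@H](CCC(OC)OC)CCCCCCCc1ccc(CC(=O)OC)o1 | intermediate
17 | methyl 2-{5-[(8R)-8-butyl-11-oxoundecyl]furan-2-yl}acetate | CCCC[C@@H](CCC=O)CCCCCCCc1ccc(CC(=O)OC)o1 | target

**Step count**

Total: 11 steps. Longest linear sequence: 10 steps (steps 1–6 and 8–11, from 1); step 7 supplies the boronate.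

**Steps most likely to fail**

Step 9 (photooxygenation). Ene hydroperoxidation at the allylic methylenes on either side of the diene may compete with the cycloaddition, and any (5Z)-diene carried over from step 6 would add sluggishly and without stereospecificity. The fallback brings the oxygen in as an epoxide and sets out from 12. Buffered mCPBA (NaHCO3, CH2Cl2, 0 °C) should give the trans monoepoxide, mainly at the alkene remote from the ester, methyl (3E)-4-{(2S,3S)-3-[(8R)-8-butyl-11,11-dimethoxyundecyl]oxiran-2-yl}but-3-enoate F1, beside its regioisomer methyl 2-{(2S,3S)-3-[(1E,10R)-10-butyl-13,13-dimethoxytridec-1-en-1-yl]oxiran-2-yl}acetate F2, each with its epoxide-face diastereomer. Both vinyl oxiranes should undergo the ring expansion catalysed by Cu(hfacac)2 (copper bis(hexafluoroacetylacetonate), toluene, 150 °C) to the same product, methyl 2-{5-[(8R)-8-butyl-11,11-dimethoxyundecyl]-2,5-dihydrofuran-2-yl}acetate F3. DDQ (1,4-dioxane, rt) then dehydrogenates F3 to furan 16, where the route is rejoined.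

Step 8 (Suzuki coupling). Under the basic aqueous conditions the doubly activated methylene of boronate 11 or of product 12 may be deprotonated, so that the alkenes migrate into conjugation with the ester, and protodeboronation may also compete. The fallback is a base-free Stille coupling and sets out from 9 and 10. Palladium-catalysed syn hydrostannation of 10 (Bu3SnH, PdCl2(PPh3)2, THF, 0 °C) should give methyl (3E)-4-(tributylstannyl)but-3-enoate F4, after separation from any internal regioisomer. F4 is then coupled with iodide 9 under neutral conditions (Pd2(dba)3, AsPh3, NMP, rt) to return to the route at 12.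

Step 10 (peroxide-to-furan rearrangement). The amine may instead trigger β-elimination of the peroxide towards the ester, or the hydroxy enone may stall or isomerise before it closes. The fallback separates O–O cleavage from oxidation and sets out from 13. Zinc dust and acetic acid (CH2Cl2, rt) reduce the peroxide to the cis-enediol methyl (3S,4Z,6R,14R)-14-butyl-3,6-dihydroxy-17,17-dimethoxyheptadec-4-enoate F5. Activated MnO2 (CH2Cl2, rt) oxidises one allylic hydroxyl of F5 to the cis-γ-hydroxy enone, which closes and dehydrates (a trace of PPTS if the hemiketal persists) to rejoin the route at 16.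

**Further compounds**

F1 | step 9 | methyl (3E)-4-{(2S,3S)-3-[(8R)-8-butyl-11,11-dimethoxyundecyl]oxiran-2-yl}but-3-enoate (trans; with its (2R,3R) diastereomer) | CCCC[C@@H](CCC(OC)OC)CCCCCCC[C@@H]1O[C@H]1/C=C/CC(=O)OC
F2 | step 9 | methyl 2-{(2S,3S)-3-[(1E,10R)-10-butyl-13,13-dimethoxytridec-1-en-1-yl]oxiran-2-yl}acetate (trans; with its (2R,3R) diastereomer) | CCCC[C@@H](CCC(OC)OC)CCCCCCC/C=C/[C@@H]1O[C@H]1CC(=O)OC
F3 | step 9 | methyl 2-{5-[(8R)-8-butyl-11,11-dimethoxyundecyl]-2,5-dihydrofuran-2-yl}acetate (ring centres as a mixture) | CCCC[C@@H](CCC(OC)OC)CCCCCCCC1C=CC(CC(=O)OC)O1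
F4 | step 8 | methyl (3E)-4-(tributylstannyl)but-3-enoate | CCCC[Sn](CCCC)(CCCC)/C=C/CC(=O)OC
F5 | step 10 | methyl (3S,4Z,6R,14R)-14-butyl-3,6-dihydroxy-17,17-dimethoxyheptadec-4-enoate | CCCC[C@@H](CCC(OC)OC)CCCCCCC[C@@H](O)/C=C\[C@H](CC(=O)OC)O
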